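**Retrosynthetic overview**
1. Target ⇐ (2S)-tris-MOM flavanone by acid removal of three MOM groups (last step).
2. The C ring (pyranone) is closed last: the O1–C2 bond and the C2 stereocentre come from a new catalytic enantioselective oxa-Michael cyclisation of a 2'-hydroxychalcone.
3. Chalcone ⇐ hexasubstituted o-hydroxyacetophenone + 4-(methoxymethoxy)benzaldehyde (Claisen–Schmidt).
4. Acetophenone ⇐ 3,5-bis(MOM-oxy)-4-methylphenol: its one free OH (the future O1, marked as an EE acetal) flanks two ortho-metalations (C-prenyl → C8, C-acetyl → C4a). This fixes the 6-methyl/8-prenyl pattern with no regioisomers.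
5. Phenol ⇐ 2-methylresorcinol (bis-MOM ether, then Ir C–H borylation/oxidation para to CH3). The A and B rings are bought as arenes.

**Assumptions (one line each)**
- The target is the (2S) enantiomer encoded by the SMILES. The 1-ethoxyethyl (EE) acetal carbon is racemic (no descriptor) and is removed before C2 is created.
- Catalyst C1 (step 7, proposed, not commercial) is the bifunctional iminophosphorane 1-[3,5-bis(trifluoromethyl)phenyl]-3-[1-{[tris(4-methoxyphenyl)-λ5-phosphanylidene]amino}-3,3-dimethylbutan-2-yl]thiourea, made from the tert-leucinol-derived azido thiourea and P(4-MeOC6H4)3 by Staudinger reaction. The enantiomer of C1 that leads to the 2S product is assigned by a test reaction.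

**Route**

Step 1
Reactants: 1 2-methylresorcinol (2-methylbenzene-1,3-diol)
Product: 2 1,3-bis(methoxymethoxy)-2-methylbenzene
Conditions: NaH (2.4 equiv), MOMCl (2.3 equiv), DMF, 0 °C → rt
Reagents that add atoms: chloromethyl methyl ether (MOMCl) COCCl
Why: Williamson-type O-alkylation of both phenoxides gives the bis-MOM ether, which survives base and organolithiums and later directs metalation.

Step 2
Reactants: 2 1,3-bis(methoxymethoxy)-2-methylbenzene
Product: 4 3,5-bis(methoxymethoxy)-4-methylphenol, via aryl pinacol boronate 3 (not isolated)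
Conditions: [Ir(OMe)(cod)]2 (1.5 mol%), dtbpy (3 mol%), B2pin2 (0.6 equiv), THF, 80 °C; then 30% H2O2, aq. NaOH, 0 °C → rt
Reagents that add atoms: bis(pinacolato)diboron CC1(C)OB(OC1(C)C)B1OC(C)(C)C(C)(C)O1 (boron of 3); hydrogen peroxide OO (oxygen of 4)
Why: Sterically controlled Ir-catalysed aromatic C–H borylation hits only the one C–H with no ortho substituent (para to CH3), and boronate oxidation (ipso-hydroxylation) gives a phenol whose free oxygen, the future O1, is distinct from the two MOM-protected oxygens.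

Step 3
Reactants: 4 3,5-bis(methoxymethoxy)-4-methylphenol
Product: 5 5-(1-ethoxyethoxy)-1,3-bis(methoxymethoxy)-2-methylbenzene
Conditions: ethyl vinyl ether (3 equiv), PPTS (5 mol%), CH2Cl2, rt
Reagents that add atoms: ethyl vinyl ether C=COCC
Why: Acid-catalysed addition of the phenol to the vinyl ether (acetal protection) installs an EE group that directs ortho-metalation and is far more acid-labile than MOM.

Step 4
Reactants: 5 5-(1-ethoxyethoxy)-1,3-bis(methoxymethoxy)-2-methylbenzene
Product: 7 1-(1-ethoxyethoxy)-3,5-bis(methoxymethoxy)-4-methyl-2-(3-methylbut-2-en-1-yl)benzene, via aryllithium 6 (not isolated)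
Conditions: n-BuLi (1.1 equiv), THF, 0 °C, 1 h; CuI (10 mol%), prenyl bromide (1.3 equiv), −78 °C → rt
Reagents that add atoms: n-butyllithium [Li]CCCC (lithium of 6); prenyl bromide (1-bromo-3-methylbut-2-ene) CC(C)=CCBr
Why: Directed ortho-metalation at one of the two equivalent C–H bonds between the OEE and OMOM groups, then Cu-catalysed SN2 allylation, gives the linear C-prenyl arene (the future C8 substituent).

Step 5
Reactants: 7 1-(1-ethoxyethoxy)-3,5-bis(methoxymethoxy)-4-methyl-2-(3-methylbut-2-en-1-yl)benzene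
Product: 10 1-[2-hydroxy-4,6-bis(methoxymethoxy)-5-methyl-3-(3-methylbut-2-en-1-yl)phenyl]ethan-1-one, via aryllithium 8 (not isolated), via EE-protected ketone 9 (not isolated)
Conditions: n-BuLi (1.2 equiv), THF, 0 °C, 1.5 h; MeC(O)N(OMe)Me, −78 → 0 °C; H2O; then PPTS (0.2 equiv), MeOH, rt
Reagents that add atoms: n-butyllithium [Li]CCCC (lithium of 8); N-methoxy-N-methylacetamide CC(=O)N(C)OC
Why: A second directed ortho-metalation at the only remaining ring C–H, Weinreb-amide acylation (the chelated tetrahedral adduct stops over-addition) and selective acetal exchange of the EE group with PPTS/MeOH unmask only the phenol that becomes O1, while both MOM ethers stay.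

Step 6
Reactants: 10 1-[2-hydroxy-4,6-bis(methoxymethoxy)-5-methyl-3-(3-methylbut-2-en-1-yl)phenyl]ethan-1-one; 11 4-(methoxymethoxy)benzaldehyde
Product: 13 (2E)-1-[2-hydroxy-4,6-bis(methoxymethoxy)-5-methyl-3-(3-methylbut-2-en-1-yl)phenyl]-3-[4-(methoxymethoxy)phenyl]prop-2-en-1-one, via aldol adduct 12 (not isolated)
Conditions: KOH (50% aq., 10 equiv), EtOH, rt, 36 h; cold dil. AcOH to pH 6
Reagents that add atoms: none
Why: Claisen–Schmidt (crossed aldol) condensation with a non-enolisable aldehyde and E1cB dehydration gives the E-chalcone; the MOM ethers are base-stable and the chelated phenoxide does not cyclise in strong base.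

Step 7
Reactants: 13 (2E)-1-[2-hydroxy-4,6-bis(methoxymethoxy)-5-methyl-3-(3-methylbut-2-en-1-yl)phenyl]-3-[4-(methoxymethoxy)phenyl]prop-2-en-1-one
Product: 14 (2S)-5,7-bis(methoxymethoxy)-2-[4-(methoxymethoxy)phenyl]-6-methyl-8-(3-methylbut-2-en-1-yl)-2,3-dihydro-4H-chromen-4-one
Conditions: C1 (10 mol%, the enantiomer that furnishes (2S)-14), toluene (0.05 M), 4 Å MS, 0 °C; AcOH quench at full conversion
Reagents that add atoms: none
Why: Proposed new method: catalytic enantioselective 6-endo-trig oxa-Michael cyclisation of an unactivated, fully substituted 2'-hydroxychalcone by a bifunctional iminophosphorane–thiourea superbase, in which the iminophosphorane deprotonates the chelated 2'-OH to a tight chiral iminophosphoranium–phenoxide ion pair while the thiourea hydrogen-bonds the enone carbonyl, so with the chosen catalyst enantiomer the phenoxide adds to the Si face of Cβ (the tert-butyl group shields the Re face) and sets C2 as S, after which the P=N–H+ returns the proton to the enolate and releases a flavanone that has no acidic OH to re-bind; the 6'-OMOM group, buttressed by 5'-methyl and 3'-prenyl, twists the aroyl group out of conjugation, which raises phenoxide nucleophilicity and makes closure strongly downhill, so the retro-oxa-Michael racemisation channel is much slower than closure and is cut off by the acid quench; the closest known reaction types are iminophosphorane-catalysed enantioselective intramolecular oxa-Michael additions of alcohols to unactivated α,β-unsaturated esters and amides and cinchona-thiourea cyclisations of ester-activated alkylidene β-ketoesters to flavanones, whereas plain 2'-hydroxychalcones have so far given only modest ee.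

Step 8
Reactants: 14 (2S)-5,7-bis(methoxymethoxy)-2-[4-(methoxymethoxy)phenyl]-6-methyl-8-(3-methylbut-2-en-1-yl)-2,3-dihydro-4H-chromen-4-one
Product: 15 (2S)-5,7-dihydroxy-2-(4-hydroxyphenyl)-6-methyl-8-(3-methylbut-2-en-1-yl)-2,3-dihydro-4H-chromen-4-one (6-methyl-8-prenylnaringenin)
Conditions: 3 M aq. HCl/MeOH (1:4), 40 °C, 2 h, N2
Reagents that add atoms: none
Why: Acid-catalysed acetal solvolysis removes all three MOM groups; C2 is not touched because flavanone ring opening is base-promoted, and the prenyl group tolerates dilute HCl in MeOH at 40 °C.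

**Compound list**
1 | 2-methylresorcinol (2-methylbenzene-1,3-diol) | Cc1c(O)cccc1O | starting material
2 | 1,3-bis(methoxymethoxy)-2-methylbenzene | COCOc1cccc(OCOC)c1C | intermediate
3 | 2-[3,5-bis(methoxymethoxy)-4-methylphenyl]-4,4,5,5-tetramethyl-1,3,2-dioxaborolane (not isolated) | Cc1c(OCOC)cc(cc1OCOC)B1OC(C)(C)C(C)(C)O1 | intermediate
4 | 3,5-bis(methoxymethoxy)-4-methylphenol | Cc1c(OCOC)cc(O)cc1OCOC | intermediate
5 | 5-(1-ethoxyethoxy)-1,3-bis(methoxymethoxy)-2-methylbenzene (racemic acetal) | CCOC(C)Oc1cc(OCOC)c(C)c(OCOC)c1 | intermediate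
6 | [2-(1-ethoxyethoxy)-4,6-bis(methoxymethoxy)-5-methylphenyl]lithium (not isolated) | CCOC(C)Oc1cc(OCOC)c(C)c(OCOC)c1[Li] | intermediate
7 | 1-(1-ethoxyethoxy)-3,5-bis(methoxymethoxy)-4-methyl-2-(3-methylbut-2-en-1-yl)benzene | CCOC(C)Oc1cc(OCOC)c(C)c(OCOC)c1CC=C(C)C | intermediate
8 | [2-(1-ethoxyethoxy)-4,6-bis(methoxymethoxy)-5-methyl-3-(3-methylbut-2-en-1-yl)phenyl]lithium (not isolated) | CCOC(C)Oc1c([Li])c(OCOC)c(C)c(OCOC)c1CC=C(C)C | intermediate
9 | 1-[2-(1-ethoxyethoxy)-4,6-bis(methoxymethoxy)-5-methyl-3-(3-methylbut-2-en-1-yl)phenyl]ethan-1-one (not isolated) | CCOC(C)Oc1c(C(C)=O)c(OCOC)c(C)c(OCOC)c1CC=C(C)C | intermediate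
10 | 1-[2-hydroxy-4,6-bis(methoxymethoxy)-5-methyl-3-(3-methylbut-2-en-1-yl)phenyl]ethan-1-one | CC(=O)c1c(O)c(CC=C(C)C)c(OCOC)c(C)c1OCOC | intermediate
11 | 4-(methoxymethoxy)benzaldehyde | COCOc1ccc(C=O)cc1 | starting material
12 | 3-hydroxy-1-[2-hydroxy-4,6-bis(methoxymethoxy)-5-methyl-3-(3-methylbut-2-en-1-yl)phenyl]-3-[4-(methoxymethoxy)phenyl]propan-1-one (racemic, not isolated) | COCOc1ccc(cc1)C(O)CC(=O)c1c(O)c(CC=C(C)C)c(OCOC)c(C)c1OCOC | intermediate
13 | (2E)-1-[2-hydroxy-4,6-bis(methoxymethoxy)-5-methyl-3-(3-methylbut-2-en-1-yl)phenyl]-3-[4-(methoxymethoxy)phenyl]prop-2-en-1-one | COCOc1ccc(/C=C/C(=O)c2c(O)c(CC=C(C)C)c(OCOC)c(C)c2OCOC)cc1 | intermediate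
14 | (2S)-5,7-bis(methoxymethoxy)-2-[4-(methoxymethoxy)phenyl]-6-methyl-8-(3-methylbut-2-en-1-yl)-2,3-dihydro-4H-chromen-4-one | CC(C)=CCc1c(OCOC)c(C)c(OCOC)c2c1O[C@H](c1ccc(OCOC)cc1)CC2=O | intermediate
15 | (2S)-5,7-dihydroxy-2-(4-hydroxyphenyl)-6-methyl-8-(3-methylbut-2-en-1-yl)-2,3-dihydro-4H-chromen-4-one (6-methyl-8-prenylnaringenin) | CC(C)=CCc1c(O)c(C)c(O)c2c1O[C@H](c1ccc(O)cc1)CC2=O | target

**Totals**
Total step count: 8. Longest linear sequence: 8 steps (1 → 15); aldehyde 11 is bought.

**Three steps most likely to fail, each with one fallback**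

Step 5 (second metalation and acylation). The risk is lateral lithiation at the benzylic/allylic prenyl CH2, or poor acylation of the very hindered aryllithium. The fallback reverses the order of the two C–C bond formations and replaces the second organolithium step by halogenation and cross-coupling. It sets out from 5 and comes back at 10. Compound 5 is lithiated as in step 4 (giving 6) and acylated with N-methoxy-N-methylacetamide to the EE-protected ketone 1-[2-(1-ethoxyethoxy)-4,6-bis(methoxymethoxy)-5-methylphenyl]ethan-1-one F1. PPTS/MeOH then gives 1-[2-hydroxy-4,6-bis(methoxymethoxy)-5-methylphenyl]ethan-1-one F2. Its single free ring position is iodinated (NIS, MeCN, 0 °C) to 1-[2-hydroxy-3-iodo-4,6-bis(methoxymethoxy)-5-methylphenyl]ethan-1-one F3. Stille coupling with tributyl(3-methylbut-2-en-1-yl)stannane (Pd(PPh3)4, DMF, 90 °C) delivers 10.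

Step 7 (the proposed new cyclisation). The risk is low ee through reversible ring opening, or low rate. The fallback uses known chemistry only; it sets out from 13 and comes back at 14. Chalcone 13 is cyclised with NaOAc in refluxing EtOH to the racemic flavanone (2RS)-5,7-bis(methoxymethoxy)-2-[4-(methoxymethoxy)phenyl]-6-methyl-8-(3-methylbut-2-en-1-yl)-2,3-dihydro-4H-chromen-4-one F4. F4 is then resolved kinetically by Ru-catalysed asymmetric transfer hydrogenation (RuCl(p-cymene)[(R,R)-TsDPEN] 1–2 mol%, HCO2H/Et3N, EtOAc, rt, stopped near 52–55% conversion). This reduces the 2R enantiomer to the cis alcohol (2R,4R)-5,7-bis(methoxymethoxy)-2-[4-(methoxymethoxy)phenyl]-6-methyl-8-(3-methylbut-2-en-1-yl)-3,4-dihydro-2H-chromen-4-ol F5 and leaves (2S)-14, which is separated by chromatography. The catalyst hand follows the usual transfer-hydrogenation model and should be confirmed on small scale.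

Step 8 (acidic MOM removal). The risk is acid-induced chroman formation from 7-OH and the prenyl group, or partial loss of ee. The fallback replaces Brønsted-acid solvolysis by silyl-transfer deacetalisation through a discrete silyl ether; it sets out from 14 and comes back at 15. Compound 14 is treated with TMSOTf and 2,2'-bipyridyl in MeCN (0 °C → rt), which converts the three aryl MOM ethers into the tris(trimethylsilyl) ether (2S)-6-methyl-8-(3-methylbut-2-en-1-yl)-5,7-bis(trimethylsilyloxy)-2-[4-(trimethylsilyloxy)phenyl]-2,3-dihydro-4H-chromen-4-one F6. Neutral aqueous hydrolysis (H2O/MeCN, rt) then gives 15 without protic acid.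

**Further compounds**
F1 | step 5 | 1-[2-(1-ethoxyethoxy)-4,6-bis(methoxymethoxy)-5-methylphenyl]ethan-1-one | CCOC(C)Oc1cc(OCOC)c(C)c(OCOC)c1C(C)=O
F2 | step 5 | 1-[2-hydroxy-4,6-bis(methoxymethoxy)-5-methylphenyl]ethan-1-one | CC(=O)c1c(O)cc(OCOC)c(C)c1OCOC
F3 | step 5 | 1-[2-hydroxy-3-iodo-4,6-bis(methoxymethoxy)-5-methylphenyl]ethan-1-one | CC(=O)c1c(O)c(I)c(OCOC)c(C)c1OCOC
F4 | step 7 | (2RS)-5,7-bis(methoxymethoxy)-2-[4-(methoxymethoxy)phenyl]-6-methyl-8-(3-methylbut-2-en-1-yl)-2,3-dihydro-4H-chromen-4-one (racemate) | CC(C)=CCc1c(OCOC)c(C)c(OCOC)c2c1OC(c1ccc(OCOC)cc1)CC2=O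
F5 | step 7 | (2R,4R)-5,7-bis(methoxymethoxy)-2-[4-(methoxymethoxy)phenyl]-6-methyl-8-(3-methylbut-2-en-1-yl)-3,4-dihydro-2H-chromen-4-ol | CC(C)=CCc1c(OCOC)c(C)c(OCOC)c2c1O[C@@H](c1ccc(OCOC)cc1)C[C@H]2O
F6 | step 8 | (2S)-6-methyl-8-(3-methylbut-2-en-1-yl)-5,7-bis(trimethylsilyloxy)-2-[4-(trimethylsilyloxy)phenyl]-2,3-dihydro-4H-chromen-4-one | CC(C)=CCc1c(O[Si](C)(C)C)c(C)c(O[Si](C)(C)C)c2c1O[C@H](c1ccc(O[Si](C)(C)C)cc1)CC2=O
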